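Percent of the substrate charged is what the peaks give us, and what we want from them is one quotient: isomer of the product over target, here called the ratio.

| setting | alpha | zeta | flask |
|---|---|---|---|
| substrate | 0.014 M | 0.022 M | 0.010 M |
| coupling partner | 1.3 equiv | 1.3 equiv | 1.30 equiv |
| remark | run made earlier | run made earlier |  |
| time |  |  | 6.0 d |

| run | time / d | isomer of the product / % | target / % |
|---|---|---|---|
| alpha | 0.833 | 7.4 | 17.6 |
| alpha | 2.50 | 18.8 | 40.8 |
| alpha | 5.00 | 25.7 | 45.8 |
| alpha | 8.00 | 26.4 | 47.7 |
| zeta | 1.67 | 17.7 | 36.9 |
| zeta | 4.00 | 22.6 | 48.4 |
| zeta | 5.00 | 24.9 | 48.7 |
| zeta | 8.00 | 25.2 | 47.7 |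

(scatter of a reading: 1 percentage point)

- ratio of isomer of the product to target at 4.0 h
- ratio of isomer of the product to target at 6.0 d
- which of isomer of the product and target there is more of at 6.0 d

- in percentages every species weighs as the substrate in it: one self-condensation product counts as two
- the numbers in the tables scatter with a standard deviation of 1 percentage point
- steps thought possible: intermediate <-> target; 2 substrate -> self-condensation product; substrate + coupling partner -> intermediate + released group; intermediate <-> isomer of the product

Which given numbers must be known well? For the late ratio the substrate charge need not be. Zeta started at a higher [substrate] than alpha, yet their last ratios, 0.553 and 0.528, differ by less than two scatter widths. The early readings are weaker: one point on the isomer of the product moves alpha's first ratio by 0.0568, but its last by 0.0210. So we pool. The first readings of both runs give 0.461, our kinetic end, and we take it for 4.0 h, which comes before any reading. The readings at the two latest times of each run give 0.538, the side of thermodynamic control.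

To join the ends, we note that formation is second order. At equal equivalents, 6.0 d in this flask therefore counts, for formation, as 4.29 d of alpha, short of 5.00 d. We commit to the midpoint, the mid-ratio 0.499, and it is below one, so target leads.

The forecast gives 0.43 and 0.51, with target ahead: “Its products are younger, so equilibration is not quite complete.” Our early end stands above its first value, our mid-ratio below its second.

The flask gives 0.451 at 4.0 h and 0.512 at 6.0 d, with target ahead, 46.3% against 23.7%.

    intermediate ⇌ target (K = 4.26, k = 0.0407 h⁻¹)
    2 substrate → self-condensation product (k = 0.480 M⁻¹ h⁻¹)
    substrate + coupling partner → intermediate + released group (k = 2.99 M⁻¹ h⁻¹)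
    intermediate ⇌ isomer of the product (K = 2.42, k = 0.0183 h⁻¹)

The rate constants from intermediate to isomer of the product and to target stand in the ratio 0.450. The mid-ratio times this flask's target gives 23.1% of isomer of the product, where the flask holds 23.7%. In the neighbour charged with 0.330 equiv of coupling partner, target is 16.5%, so the mid-ratio gives 8.23%. The computed amount there is 8.40%, a ratio of 0.510.

(The numbers in the tables stem from a simulated flask with constants of no real substance.)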